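## Retrosynthetic overview

Germacrane numbering is used: ring C1–C10, lactone carbons C11–C13 on C7 with C6–O, ester carbon C14 on C10, methyl C15 on C4.

1. The γ-lactone and the ten-membered ring are opened together at C6–C7: intramolecular indium allylation/lactonisation of a seco (Z)-enal carrying a (Z)-2-(bromomethyl)enoate.
2. C1=C10 is cut by cross-metathesis into a west C1–C6 vinyl-oxirane enal and an east C7–C14 acrylate/allylic bromide that already carries both acyloxy groups.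
3. West: cis-vinyl oxirane from a syn-chlorohydrin made by phosphoric-acid-catalysed (Z)-γ-chloroallylboration of 5-hydroxy-4-methylfuranone; the butenolide locks the 4Z olefin.
4. East: C8 by amine-catalysed α-oxyamination of 3-silyloxypropanal, C9 by a β-isocupreidine Morita–Baylis–Hillman reaction; side-chain acids from tiglic acid (Ru–BINAP hydrogenation) and benzyl tiglate (Shi epoxidation, acetate opening).
5. Ring order: oxirane (step 3), then carbocycle and γ-lactone in the same last step (step 18).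

Assumption: each named catalyst enantiomer is the one that gives the drawn configuration under the accepted model for its catalyst class.

## Route

Step 1
Reactants: 1 allyl chloride (3-chloroprop-1-ene)
Product: 3 2-[(2Z)-3-chloroprop-2-en-1-yl]-4,4,5,5-tetramethyl-1,3,2-dioxaborolane, via (Z)-3-chloroallyllithium 2 (not isolated)
Conditions: LiN(i-Pr)2, 2-isopropoxy-4,4,5,5-tetramethyl-1,3,2-dioxaborolane (in situ trap), THF, −95 °C; then HCl in Et2O, −78 → 0 °C
Reagents that add atoms: 2-isopropoxy-4,4,5,5-tetramethyl-1,3,2-dioxaborolane, CC(C)OB1OC(C)(C)C(C)(C)O1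
Why: γ-Deprotonation of allyl chloride gives the chelated (Z)-γ-chloroallyllithium, which is trapped by the borate as it forms and releases the pinacol allylboronate on acidification (lithiation–borylation).

Step 2
Reactants: 4 5-hydroxy-4-methylfuran-2(5H)-one (racemic hemiacetal in equilibrium with its achiral open form); 3 2-[(2Z)-3-chloroprop-2-en-1-yl]-4,4,5,5-tetramethyl-1,3,2-dioxaborolane
Product: 7 (5S)-5-[(1S)-1-chloroprop-2-en-1-yl]-4-methylfuran-2(5H)-one, via open-chain aldehyde acid 5 (not isolated), via O-boryl chlorohydrin acid 6 (not isolated)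
Conditions: (R)-3,3′-bis(2,4,6-triisopropylphenyl)-1,1′-binaphthyl-2,2′-diyl hydrogen phosphate [(R)-TRIP, 10 mol %], 4 Å molecular sieves, toluene, −30 °C, then 23 °C
Reagents that add atoms: none
Why: Proposed new method: chiral-phosphoric-acid-catalysed (Z)-γ-chloroallylboration of a pseudo-acid, in which ring–chain tautomer 5 supplies the aldehyde, the catalyst hydrogen-bonds to a boronate oxygen and to the formyl hydrogen so that the six-membered chair transition state adds to the Re face (ring C5, S) with the (Z)-chlorine axial (syn chlorohydrin, C1′ S), and borate 6 lactonises to lock the (Z)-olefin; the closest known reactions are phosphoric-acid-catalysed allyl- and crotylboration of aldehydes with pinacol boronates and the uncatalysed or isopinocampheylborane versions of (Z)-γ-chloroallylboration.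

Step 3
Reactants: 7 (5S)-5-[(1S)-1-chloroprop-2-en-1-yl]-4-methylfuran-2(5H)-one
Product: 10 (2Z)-3-[(2S,3R)-3-ethenyloxiran-2-yl]but-2-enal, via lactol 8 (not isolated), via hydroxy enal 9 (not isolated)
Conditions: i-Bu2AlH (1.05 equiv), CH2Cl2, −78 °C; then MeOH, K2CO3, −78 → 0 °C
Reagents that add atoms: none
Why: Low-temperature hydride reduction of the butenolide stops at the lactol, whose open hydroxy-enal form closes to the cis-oxirane by intramolecular SN2 with inversion at the chloride carbon (Williamson-type epoxide closure), keeping the ring-derived (Z)-olefin.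

Step 4
Reactants: 11 tiglic acid [(2E)-2-methylbut-2-enoic acid]
Product: 12 (2R)-2-methylbutanoic acid
Conditions: Ru(OAc)2[(R)-BINAP] (0.5 mol %), H2 (4 atm), MeOH, 23 °C
Reagents that add atoms: none
Why: Noyori asymmetric hydrogenation of an α,β-unsaturated acid, in which the carboxylate-bound Ru–BINAP hydride delivers hydrogen to one olefin face and sets C2 (R).

Step 5
Reactants: 13 benzyl tiglate [benzyl (2E)-2-methylbut-2-enoate]
Product: 14 benzyl (2S,3R)-2,3-dimethyloxirane-2-carboxylate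
Conditions: 1,2-O-isopropylidene-4,5-di-O-acetyl-β-D-erythro-2,3-hexodiulo-2,6-pyranose (D-fructose-derived ketone, 25 mol %), KHSO5 (as Oxone), NaHCO3, Bu4NHSO4, MeCN/aq. Na2EDTA, 0 °C
Reagents that add atoms: potassium peroxymonosulfate (Oxone), [K+].[O-]S(=O)(=O)OO
Why: Shi epoxidation, in which the chiral dioxirane transfers oxygen through a spiro transition state to one face of the trisubstituted enoate and sets both oxirane carbons (2S,3R).

Step 6
Reactants: 14 benzyl (2S,3R)-2,3-dimethyloxirane-2-carboxylate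
Product: 15 benzyl (2S,3S)-3-acetoxy-2-hydroxy-2-methylbutanoate
Conditions: AcOH (solvent), CsOAc (0.2 equiv), 70 °C
Reagents that add atoms: acetic acid, CC(=O)O
Why: Acetate opens the glycidic ester by SN2 at C3 (the carbon that is neither quaternary nor α to the ester) with inversion, giving the (2S,3S) hydroxy acetate and leaving C2 untouched.

Step 7
Reactants: 15 benzyl (2S,3S)-3-acetoxy-2-hydroxy-2-methylbutanoate
Product: 16 (2S,3S)-3-acetoxy-2-hydroxy-2-methylbutanoic acid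
Conditions: H2 (1 atm), Pd on carbon (Pd/C, 10 %), EtOAc, 23 °C
Reagents that add atoms: none
Why: Hydrogenolysis of the benzyl ester frees the acid without touching the acetate or the stereocentres.

Step 8
Reactants: 17 3-[(tert-butyldiphenylsilyl)oxy]propanal
Product: 18 (2S)-3-[(tert-butyldiphenylsilyl)oxy]-2-[(2,2,6,6-tetramethylpiperidin-1-yl)oxy]propanal
Conditions: (2S,5S)-5-benzyl-2-tert-butyl-3-methylimidazolidin-4-one·TFA (20 mol %), CuCl2 (10 mol %), TEMPO (1.2 equiv), air, DMF, −10 °C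
Reagents that add atoms: TEMPO [(2,2,6,6-tetramethylpiperidin-1-yl)oxyl], CC1(C)CCCC(C)(C)N1[O]
Why: Enamine catalysis (α-oxyamination), in which the imidazolidinone enamine is oxygenated by copper-activated TEMPO on its unshielded face, setting the α-carbon (future C8) as S in a configurationally stable aldehyde.

Step 9
Reactants: 18 (2S)-3-[(tert-butyldiphenylsilyl)oxy]-2-[(2,2,6,6-tetramethylpiperidin-1-yl)oxy]propanal; 19 1,1,1,3,3,3-hexafluoropropan-2-yl acrylate
Product: 21 methyl (3S,4S)-5-[(tert-butyldiphenylsilyl)oxy]-3-hydroxy-2-methylidene-4-[(2,2,6,6-tetramethylpiperidin-1-yl)oxy]pentanoate, via hexafluoroisopropyl ester 20 (not isolated)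
Conditions: β-isocupreidine (10 mol %), DMF, −55 °C; then MeOH, Et3N, 0 → 23 °C
Reagents that add atoms: methanol, CO
Why: Asymmetric Morita–Baylis–Hillman reaction, in which the bifunctional cinchona amine/phenol catalyst controls the aldehyde face and sets the carbinol (future C9) as 3S, syn to C4, after which the activated fluoro ester is exchanged for the methyl ester.

Step 10
Reactants: 21 methyl (3S,4S)-5-[(tert-butyldiphenylsilyl)oxy]-3-hydroxy-2-methylidene-4-[(2,2,6,6-tetramethylpiperidin-1-yl)oxy]pentanoate; 12 (2R)-2-methylbutanoic acid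
Product: 22 methyl (3S,4S)-5-[(tert-butyldiphenylsilyl)oxy]-2-methylidene-3-{[(2R)-2-methylbutanoyl]oxy}-4-[(2,2,6,6-tetramethylpiperidin-1-yl)oxy]pentanoate
Conditions: DCC, DMAP (0.1 equiv), CH2Cl2, 0 → 23 °C
Reagents that add atoms: none
Why: Steglich esterification of the allylic alcohol proceeds with retention at C3 and puts the first natural side chain in place.

Step 11
Reactants: 22 methyl (3S,4S)-5-[(tert-butyldiphenylsilyl)oxy]-2-methylidene-3-{[(2R)-2-methylbutanoyl]oxy}-4-[(2,2,6,6-tetramethylpiperidin-1-yl)oxy]pentanoate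
Product: 23 methyl (3S,4S)-5-[(tert-butyldiphenylsilyl)oxy]-4-hydroxy-2-methylidene-3-{[(2R)-2-methylbutanoyl]oxy}pentanoate
Conditions: Zn dust, AcOH/THF/H2O (3:1:1), 50 °C
Reagents that add atoms: none
Why: Reductive N–O cleavage of the alkoxyamine frees the C4 hydroxyl with retention, and the robust silyl ether and the acrylate survive the acidic zinc conditions.

Step 12
Reactants: 23 methyl (3S,4S)-5-[(tert-butyldiphenylsilyl)oxy]-4-hydroxy-2-methylidene-3-{[(2R)-2-methylbutanoyl]oxy}pentanoate; 16 (2S,3S)-3-acetoxy-2-hydroxy-2-methylbutanoic acid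
Product: 24 methyl (3S,4S)-4-{[(2S,3S)-3-acetoxy-2-hydroxy-2-methylbutanoyl]oxy}-5-[(tert-butyldiphenylsilyl)oxy]-2-methylidene-3-{[(2R)-2-methylbutanoyl]oxy}pentanoate
Conditions: EDC·HCl, DMAP (0.2 equiv), CH2Cl2, 0 °C
Reagents that add atoms: none
Why: Steglich esterification acylates the secondary C4 hydroxyl with retention, while the tertiary hydroxyl of the acid is too hindered to compete and the low temperature suppresses 1,2-acyl migration.

Step 13
Reactants: 24 methyl (3S,4S)-4-{[(2S,3S)-3-acetoxy-2-hydroxy-2-methylbutanoyl]oxy}-5-[(tert-butyldiphenylsilyl)oxy]-2-methylidene-3-{[(2R)-2-methylbutanoyl]oxy}pentanoate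
Product: 25 methyl (3S,4S)-4-{[(2S,3S)-3-acetoxy-2-hydroxy-2-methylbutanoyl]oxy}-5-hydroxy-2-methylidene-3-{[(2R)-2-methylbutanoyl]oxy}pentanoate
Conditions: HF·pyridine, pyridine/THF, 0 → 23 °C
Reagents that add atoms: none
Why: Buffered fluoride desilylation frees the primary alcohol under mildly acidic conditions that do not move the esters.

Step 14
Reactants: 25 methyl (3S,4S)-4-{[(2S,3S)-3-acetoxy-2-hydroxy-2-methylbutanoyl]oxy}-5-hydroxy-2-methylidene-3-{[(2R)-2-methylbutanoyl]oxy}pentanoate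
Product: 26 methyl (3S,4R)-4-{[(2S,3S)-3-acetoxy-2-hydroxy-2-methylbutanoyl]oxy}-2-methylidene-3-{[(2R)-2-methylbutanoyl]oxy}-5-oxopentanoate
Conditions: Dess–Martin periodinane, NaHCO3, CH2Cl2, 0 → 23 °C; used crude
Reagents that add atoms: none
Why: Dess–Martin oxidation gives the aldehyde under neutral conditions that avoid β-elimination or epimerisation (the descriptor at C4 changes only through priority).

Step 15
Reactants: 26 methyl (3S,4R)-4-{[(2S,3S)-3-acetoxy-2-hydroxy-2-methylbutanoyl]oxy}-2-methylidene-3-{[(2R)-2-methylbutanoyl]oxy}-5-oxopentanoate; 27 methyl propiolate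
Product: 29 dimethyl (3S,4S)-4-{[(2S,3S)-3-acetoxy-2-hydroxy-2-methylbutanoyl]oxy}-5-hydroxy-2,6-dimethylidene-3-{[(2R)-2-methylbutanoyl]oxy}heptanedioate (C5 epimers), via vinylalane 28 (not isolated)
Conditions: i-Bu2AlH, N-methylmorpholine N-oxide, THF, 0 °C, then 27; then 26, 0 → 23 °C
Reagents that add atoms: none
Why: Vinylalumination (an aluminium-based Morita–Baylis–Hillman surrogate): hydroalumination of the propiolate gives an α-alumino acrylate that adds to the aldehyde without amine base, so the acyloxy groups are not eliminated, and the new carbinol configuration does not matter because it is erased in the next step.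

Step 16
Reactants: 29 dimethyl (3S,4S)-4-{[(2S,3S)-3-acetoxy-2-hydroxy-2-methylbutanoyl]oxy}-5-hydroxy-2,6-dimethylidene-3-{[(2R)-2-methylbutanoyl]oxy}heptanedioate
Product: 30 dimethyl (2Z,4S,5S)-4-{[(2S,3S)-3-acetoxy-2-hydroxy-2-methylbutanoyl]oxy}-2-(bromomethyl)-6-methylidene-5-{[(2R)-2-methylbutanoyl]oxy}hept-2-enedioate
Conditions: NBS, Me2S, CH2Cl2, 0 → 23 °C
Reagents that add atoms: N-bromosuccinimide, O=C1CCC(=O)N1Br
Why: Corey–Kim-type activation of the allylic alcohol and SN2′ attack by bromide gives the rearranged (Z)-2-(bromomethyl)enoate with the chain trans to the ester, as is general for Baylis–Hillman alcohols.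

Step 17
Reactants: 30 dimethyl (2Z,4S,5S)-4-{[(2S,3S)-3-acetoxy-2-hydroxy-2-methylbutanoyl]oxy}-2-(bromomethyl)-6-methylidene-5-{[(2R)-2-methylbutanoyl]oxy}hept-2-enedioate; 10 (2Z)-3-[(2S,3R)-3-ethenyloxiran-2-yl]but-2-enal (3 equiv)
Product: 31 dimethyl (2Z,4S,5S,6E)-4-{[(2S,3S)-3-acetoxy-2-hydroxy-2-methylbutanoyl]oxy}-2-(bromomethyl)-5-{[(2R)-2-methylbutanoyl]oxy}-6-({(2R,3S)-3-[(2Z)-4-oxobut-2-en-2-yl]oxiran-2-yl}methylidene)hept-2-enedioate
Conditions: second-generation Hoveyda–Grubbs catalyst (15 mol %), 1,4-benzoquinone (10 mol %), CH2Cl2, 40 °C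
Reagents that add atoms: none
Why: Olefin cross-metathesis between the only two terminal alkenes (vinyl oxirane and 2-substituted acrylate) gives the trisubstituted enoate with the oxirane trans to the ester (thermodynamic geometry, ring-cis C2/C9), the trisubstituted olefins and the allylic bromide being inert to the phosphine-free catalyst.

Step 18
Reactants: 31 dimethyl (2Z,4S,5S,6E)-4-{[(2S,3S)-3-acetoxy-2-hydroxy-2-methylbutanoyl]oxy}-2-(bromomethyl)-5-{[(2R)-2-methylbutanoyl]oxy}-6-({(2R,3S)-3-[(2Z)-4-oxobut-2-en-2-yl]oxiran-2-yl}methylidene)hept-2-enedioate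
Product: 33 CNP0402153.1, via hydroxy ester 32 (not isolated)
Conditions: indium powder (4 equiv), THF/H2O (3:1), 2 mM, 23 °C; then PPTS (10 mol %), CH2Cl2, 23 °C
Reagents that add atoms: none
Why: Intramolecular Barbier allylation, in which the (Z)-allylindium adds through its γ-carbon to the (Z)-enal in a cyclic six-membered transition state (syn adduct) with the aldehyde approaching C7 anti to the C8–O bond while C8–H eclipses the olefin, which closes the ten-membered ring and sets C6 (R) and C7 (R), and the cis-disposed hydroxyl then lactonises onto the methyl ester.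

## Compound list

1 | allyl chloride (3-chloroprop-1-ene) | C=CCCl | starting material
2 | (Z)-3-chloroallyllithium | [Li]C/C=C\Cl | intermediate
3 | 2-[(2Z)-3-chloroprop-2-en-1-yl]-4,4,5,5-tetramethyl-1,3,2-dioxaborolane | Cl/C=C\CB1OC(C)(C)C(C)(C)O1 | intermediate
4 | 5-hydroxy-4-methylfuran-2(5H)-one (racemic hemiacetal) | CC1=CC(=O)OC1O | starting material
5 | (2Z)-3-methyl-4-oxobut-2-enoic acid (open tautomer of 4) | O=C/C(C)=C\C(=O)O | intermediate
6 | (2Z,4S,5S)-5-chloro-3-methyl-4-[(4,4,5,5-tetramethyl-1,3,2-dioxaborolan-2-yl)oxy]hepta-2,6-dienoic acid | OC(=O)/C=C(/C)[C@H](OB1OC(C)(C)C(C)(C)O1)[C@@H](Cl)C=C | intermediate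
7 | (5S)-5-[(1S)-1-chloroprop-2-en-1-yl]-4-methylfuran-2(5H)-one | O=C1C=C(C)[C@@H]([C@@H](Cl)C=C)O1 | intermediate
8 | (5S)-5-[(1S)-1-chloroprop-2-en-1-yl]-4-methyl-2,5-dihydrofuran-2-ol (C2 epimers) | OC1C=C(C)[C@@H]([C@@H](Cl)C=C)O1 | intermediate
9 | (2Z,4S,5S)-5-chloro-4-hydroxy-3-methylhepta-2,6-dienal | O=C/C=C(/C)[C@H](O)[C@@H](Cl)C=C | intermediate
10 | (2Z)-3-[(2S,3R)-3-ethenyloxiran-2-yl]but-2-enal | O=C/C=C(/C)[C@@H]1O[C@@H]1C=C | intermediate
11 | tiglic acid, (2E)-2-methylbut-2-enoic acid | C/C=C(\C)C(=O)O | starting material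
12 | (2R)-2-methylbutanoic acid | CC[C@@H](C)C(=O)O | intermediate
13 | benzyl tiglate, benzyl (2E)-2-methylbut-2-enoate | C/C=C(\C)C(=O)OCc1ccccc1 | starting material
14 | benzyl (2S,3R)-2,3-dimethyloxirane-2-carboxylate | O=C(OCc1ccccc1)[C@@]1(C)O[C@@H]1C | intermediate
15 | benzyl (2S,3S)-3-acetoxy-2-hydroxy-2-methylbutanoate | O=C(OCc1ccccc1)[C@@](C)(O)[C@H](C)OC(C)=O | intermediate
16 | (2S,3S)-3-acetoxy-2-hydroxy-2-methylbutanoic acid | OC(=O)[C@@](C)(O)[C@H](C)OC(C)=O | intermediate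
17 | 3-[(tert-butyldiphenylsilyl)oxy]propanal | O=CCCO[Si](c1ccccc1)(c1ccccc1)C(C)(C)C | starting material
18 | (2S)-3-[(tert-butyldiphenylsilyl)oxy]-2-[(2,2,6,6-tetramethylpiperidin-1-yl)oxy]propanal | O=C[C@@H](ON1C(C)(C)CCCC1(C)C)CO[Si](c1ccccc1)(c1ccccc1)C(C)(C)C | intermediate
19 | 1,1,1,3,3,3-hexafluoropropan-2-yl acrylate | C=CC(=O)OC(C(F)(F)F)C(F)(F)F | starting material
20 | 1,1,1,3,3,3-hexafluoropropan-2-yl (3S,4S)-5-[(tert-butyldiphenylsilyl)oxy]-3-hydroxy-2-methylidene-4-[(2,2,6,6-tetramethylpiperidin-1-yl)oxy]pentanoate | C=C(C(=O)OC(C(F)(F)F)C(F)(F)F)[C@H](O)[C@@H](ON1C(C)(C)CCCC1(C)C)CO[Si](c1ccccc1)(c1ccccc1)C(C)(C)C | intermediate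
21 | methyl (3S,4S)-5-[(tert-butyldiphenylsilyl)oxy]-3-hydroxy-2-methylidene-4-[(2,2,6,6-tetramethylpiperidin-1-yl)oxy]pentanoate | C=C(C(=O)OC)[C@H](O)[C@@H](ON1C(C)(C)CCCC1(C)C)CO[Si](c1ccccc1)(c1ccccc1)C(C)(C)C | intermediate
22 | methyl (3S,4S)-5-[(tert-butyldiphenylsilyl)oxy]-2-methylidene-3-{[(2R)-2-methylbutanoyl]oxy}-4-[(2,2,6,6-tetramethylpiperidin-1-yl)oxy]pentanoate | C=C(C(=O)OC)[C@H](OC(=O)[C@H](C)CC)[C@@H](ON1C(C)(C)CCCC1(C)C)CO[Si](c1ccccc1)(c1ccccc1)C(C)(C)C | intermediate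
23 | methyl (3S,4S)-5-[(tert-butyldiphenylsilyl)oxy]-4-hydroxy-2-methylidene-3-{[(2R)-2-methylbutanoyl]oxy}pentanoate | C=C(C(=O)OC)[C@H](OC(=O)[C@H](C)CC)[C@@H](O)CO[Si](c1ccccc1)(c1ccccc1)C(C)(C)C | intermediate
24 | methyl (3S,4S)-4-{[(2S,3S)-3-acetoxy-2-hydroxy-2-methylbutanoyl]oxy}-5-[(tert-butyldiphenylsilyl)oxy]-2-methylidene-3-{[(2R)-2-methylbutanoyl]oxy}pentanoate | C=C(C(=O)OC)[C@H](OC(=O)[C@H](C)CC)[C@@H](OC(=O)[C@@](C)(O)[C@H](C)OC(C)=O)CO[Si](c1ccccc1)(c1ccccc1)C(C)(C)C | intermediate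
25 | methyl (3S,4S)-4-{[(2S,3S)-3-acetoxy-2-hydroxy-2-methylbutanoyl]oxy}-5-hydroxy-2-methylidene-3-{[(2R)-2-methylbutanoyl]oxy}pentanoate | C=C(C(=O)OC)[C@H](OC(=O)[C@H](C)CC)[C@@H](OC(=O)[C@@](C)(O)[C@H](C)OC(C)=O)CO | intermediate
26 | methyl (3S,4R)-4-{[(2S,3S)-3-acetoxy-2-hydroxy-2-methylbutanoyl]oxy}-2-methylidene-3-{[(2R)-2-methylbutanoyl]oxy}-5-oxopentanoate | C=C(C(=O)OC)[C@H](OC(=O)[C@H](C)CC)[C@@H](OC(=O)[C@@](C)(O)[C@H](C)OC(C)=O)C=O | intermediate
27 | methyl propiolate | C#CC(=O)OC | starting material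
28 | [1-(methoxycarbonyl)ethenyl]bis(2-methylpropyl)alane | C=C(C(=O)OC)[Al](CC(C)C)CC(C)C | intermediate
29 | dimethyl (3S,4S)-4-{[(2S,3S)-3-acetoxy-2-hydroxy-2-methylbutanoyl]oxy}-5-hydroxy-2,6-dimethylidene-3-{[(2R)-2-methylbutanoyl]oxy}heptanedioate (C5 epimers) | C=C(C(=O)OC)[C@H](OC(=O)[C@H](C)CC)[C@@H](OC(=O)[C@@](C)(O)[C@H](C)OC(C)=O)C(O)C(=C)C(=O)OC | intermediate
30 | dimethyl (2Z,4S,5S)-4-{[(2S,3S)-3-acetoxy-2-hydroxy-2-methylbutanoyl]oxy}-2-(bromomethyl)-6-methylidene-5-{[(2R)-2-methylbutanoyl]oxy}hept-2-enedioate | C=C(C(=O)OC)[C@H](OC(=O)[C@H](C)CC)[C@@H](OC(=O)[C@@](C)(O)[C@H](C)OC(C)=O)/C=C(\CBr)C(=O)OC | intermediate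
31 | dimethyl (2Z,4S,5S,6E)-4-{[(2S,3S)-3-acetoxy-2-hydroxy-2-methylbutanoyl]oxy}-2-(bromomethyl)-5-{[(2R)-2-methylbutanoyl]oxy}-6-({(2R,3S)-3-[(2Z)-4-oxobut-2-en-2-yl]oxiran-2-yl}methylidene)hept-2-enedioate | O=C/C=C(/C)[C@@H]1O[C@@H]1/C=C(/C(=O)OC)[C@H](OC(=O)[C@H](C)CC)[C@@H](OC(=O)[C@@](C)(O)[C@H](C)OC(C)=O)/C=C(\CBr)C(=O)OC | intermediate
32 | methyl 2-[(1(10)E,2R,3S,4Z,6R,7R,8S,9S)-2,3-epoxy-6-hydroxy-14-methoxy-14-oxo-8,9-diacyloxygermacra-1(10),4-dien-7-yl]acrylate (ring-closed hydroxy ester, acyl groups as in 33) | C=C(C(=O)OC)[C@@H]1[C@H](O)/C=C(/C)[C@@H]2O[C@@H]2/C=C(/C(=O)OC)[C@H](OC(=O)[C@H](C)CC)[C@H]1OC(=O)[C@@](C)(O)[C@H](C)OC(C)=O | intermediate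
33 | CNP0402153.1: methyl (1(10)E,2R,3S,4Z,6R,7R,8S,9S)-8-{[(2S,3S)-3-acetoxy-2-hydroxy-2-methylbutanoyl]oxy}-2,3-epoxy-9-{[(2R)-2-methylbutanoyl]oxy}-12-oxogermacra-1(10),4,11(13)-trien-12,6-olid-14-oate (cis-fused lactone) | C=C1C(=O)O[C@@H]2/C=C(/C)[C@@H]3O[C@@H]3/C=C(/C(=O)OC)[C@H](OC(=O)[C@H](C)CC)[C@@H](OC(=O)[C@@](C)(O)[C@H](C)OC(C)=O)[C@H]12 | target

## Step count and risks

Total step count: 18. Longest linear sequence: 11 (steps 8 to 18).

Three steps most likely to fail: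

**Step 2 (proposed new chloroallylboration).** The open aldehyde form 5 is a minor tautomer and its own carboxylic acid may promote a racemic background reaction, so rate and enantiomeric excess are uncertain. The fallback uses known stoichiometric reagent control. It sets out from 4, which is O-methylated with TMSCHN2 (MeOH/toluene, 0 °C) to the open-chain methyl (2Z)-3-methyl-4-oxobut-2-enoate F1. F1 is treated at −95 °C with (Z)-γ-chloroallyl-diisopinocampheylborane, made in the flask from 1, LiN(c-Hex)2, (+)-Ipc2BOMe and BF3·OEt2 (Oehlschlager–Brown chloroallylboration). Ethanolamine work-up gives methyl (2Z,4S,5S)-5-chloro-4-hydroxy-3-methylhepta-2,6-dienoate F2. F2 lactonises with PPTS in CH2Cl2, and the route is rejoined at 7.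

**Step 17 (cross-metathesis).** The 2-substituted acrylate in 30 is hindered, and 10 is heat- and acid-sensitive. The fallback changes the order of bond formation, so that the metathesis becomes ring-closing. It sets out from 10 and 30. These are first joined by intermolecular indium allylation (In, THF/H2O, 23 °C, then PPTS) to the open-chain cis-lactone methyl (3S,4S)-4-{[(2S,3S)-3-acetoxy-2-hydroxy-2-methylbutanoyl]oxy}-4-[(2R,3R)-2-{(1Z)-2-[(2S,3R)-3-ethenyloxiran-2-yl]prop-1-en-1-yl}-4-methylidene-5-oxooxolan-3-yl]-2-methylidene-3-{[(2R)-2-methylbutanoyl]oxy}butanoate F3. F3 is then closed by ring-closing metathesis (second-generation Hoveyda–Grubbs catalyst, toluene, 1 mM, 60 °C), and the route is rejoined at 33. The lactone methylene is a competing metathesis site in F3, so this path is itself uncertain.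

**Step 18 (macrocyclising allylation).** The allylindium may lose the C8 acyloxy group by 1,4-elimination, may add with the wrong facial sense at C7, or may oligomerise. The fallback replaces the metal-mediated Barbier step by a metal-free allylboration through a closed chair transition state. It sets out from 30, which is borylated with B2pin2 and Pd2(dba)3 (toluene, 23 °C, no base) to dimethyl (2E,4S,5S)-4-{[(2S,3S)-3-acetoxy-2-hydroxy-2-methylbutanoyl]oxy}-6-methylidene-5-{[(2R)-2-methylbutanoyl]oxy}-2-[(4,4,5,5-tetramethyl-1,3,2-dioxaborolan-2-yl)methyl]hept-2-enedioate F4. Cross-metathesis of F4 with 10, under the conditions of step 17, gives dimethyl (2E,4S,5S,6E)-4-{[(2S,3S)-3-acetoxy-2-hydroxy-2-methylbutanoyl]oxy}-5-{[(2R)-2-methylbutanoyl]oxy}-6-({(2R,3S)-3-[(2Z)-4-oxobut-2-en-2-yl]oxiran-2-yl}methylidene)-2-[(4,4,5,5-tetramethyl-1,3,2-dioxaborolan-2-yl)methyl]hept-2-enedioate F5. Heating F5 in toluene (2 mM, 70 °C) brings about intramolecular allylboration and lactonisation, and the route is rejoined at 33.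

Further compounds
F1 | step 2 | methyl (2Z)-3-methyl-4-oxobut-2-enoate | COC(=O)/C=C(/C)C=O
F2 | step 2 | methyl (2Z,4S,5S)-5-chloro-4-hydroxy-3-methylhepta-2,6-dienoate | COC(=O)/C=C(/C)[C@H](O)[C@@H](Cl)C=C
F3 | step 17 | methyl (3S,4S)-4-{[(2S,3S)-3-acetoxy-2-hydroxy-2-methylbutanoyl]oxy}-4-[(2R,3R)-2-{(1Z)-2-[(2S,3R)-3-ethenyloxiran-2-yl]prop-1-en-1-yl}-4-methylidene-5-oxooxolan-3-yl]-2-methylidene-3-{[(2R)-2-methylbutanoyl]oxy}butanoate | C=C1C(=O)O[C@H](/C=C(/C)[C@@H]2O[C@@H]2C=C)[C@@H]1[C@H](OC(=O)[C@@](C)(O)[C@H](C)OC(C)=O)[C@@H](OC(=O)[C@H](C)CC)C(=C)C(=O)OC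
F4 | step 18 | dimethyl (2E,4S,5S)-4-{[(2S,3S)-3-acetoxy-2-hydroxy-2-methylbutanoyl]oxy}-6-methylidene-5-{[(2R)-2-methylbutanoyl]oxy}-2-[(4,4,5,5-tetramethyl-1,3,2-dioxaborolan-2-yl)methyl]hept-2-enedioate | C=C(C(=O)OC)[C@H](OC(=O)[C@H](C)CC)[C@@H](OC(=O)[C@@](C)(O)[C@H](C)OC(C)=O)/C=C(\CB1OC(C)(C)C(C)(C)O1)C(=O)OC
F5 | step 18 | dimethyl (2E,4S,5S,6E)-4-{[(2S,3S)-3-acetoxy-2-hydroxy-2-methylbutanoyl]oxy}-5-{[(2R)-2-methylbutanoyl]oxy}-6-({(2R,3S)-3-[(2Z)-4-oxobut-2-en-2-yl]oxiran-2-yl}methylidene)-2-[(4,4,5,5-tetramethyl-1,3,2-dioxaborolan-2-yl)methyl]hept-2-enedioate | O=C/C=C(/C)[C@@H]1O[C@@H]1/C=C(/C(=O)OC)[C@H](OC(=O)[C@H](C)CC)[C@@H](OC(=O)[C@@](C)(O)[C@H](C)OC(C)=O)/C=C(\CB1OC(C)(C)C(C)(C)O1)C(=O)OC
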